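The oxocane carbons C9–C10, flanked by the ring methylenes C8 and C11, are mapped onto acetylene. In one pot, lithium acetylide is alkylated by the cis-epoxy triflate 6 (C3–C8) and, after a second lithiation, opens the terminal epoxide 9 (C11–C15). This forms C8–C9 and C10–C11 and joins both halves with all four of their stereocentres in place. The alkyne then becomes the ring Z-alkene. An 8-exo hydroxy-epoxide cyclisation (O–C7) closes the oxocene, and transannular bromoetherification of C9=C10 by the C6 hydroxyl builds the tetrahydrofuran ring (O–C9) and the C10 bromide of the 2,8-dioxabicyclo[5.2.1]decane.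

Key step: step 7

Remark on numbering: carbons are counted C1 (alkyne CH) to C15 (ethyl CH3) along the chain. The target is 6S,7S,9S,10S,12S,13R, with the oxocane oxygen on C7/C13 and the tetrahydrofuran oxygen on C6/C9.

Assumption: (2R,2'R)-2,2'-bioxirane and 1,3-bis[tri(propan-2-yl)silyl]prop-1-yne are purchased; the minor enantiomer of 5 becomes a separable diastereomer after step 7.

Step 1
Reactants: 1 prop-2-yn-1-ol; 2 3-bromoprop-1-ene (allyl bromide)
Product: 3 hex-5-en-2-yn-1-ol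
Conditions: CuI (10 mol%), NaI (cat.), K2CO3, DMF, rt
Reagents that add atoms: none
Why: Copper-catalysed coupling of a terminal alkyne with an allylic halide should give the skipped enyne without protecting the hydroxyl; no stereocentre is formed.

Step 2
Reactants: 3 hex-5-en-2-yn-1-ol
Product: 4 (2Z)-hexa-2,5-dien-1-ol
Conditions: H2 (1 atm), Pd/CaCO3 poisoned with Pb(OAc)2, quinoline, EtOAc, rt
Reagents that add atoms: none
Why: Lindlar semihydrogenation adds H2 syn to the alkyne and so sets the Z geometry, while the poisoned catalyst should spare the terminal alkene if uptake is stopped at one equivalent.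

Step 3
Reactants: 4 (2Z)-hexa-2,5-dien-1-ol
Product: 5 [(2R,3S)-3-(prop-2-en-1-yl)oxiran-2-yl]methanol
Conditions: Ti(OiPr)4 (10 mol%), D-(−)-diisopropyl tartrate (12 mol%), t-BuOOH, 4 Å MS, CH2Cl2, −20 °C
Reagents that add atoms: tert-butyl hydroperoxide CC(C)(C)OO
Why: Sharpless asymmetric epoxidation acts only on the allylic alkene; the D-(−)-tartrate ligand sets C7 as R and the Z geometry translates into the cis epoxide with C6 as S.

Step 4
Reactants: 5 [(2R,3S)-3-(prop-2-en-1-yl)oxiran-2-yl]methanol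
Product: 6 [(2R,3S)-3-(prop-2-en-1-yl)oxiran-2-yl]methyl trifluoromethanesulfonate
Conditions: Tf2O, 2,6-lutidine, CH2Cl2, −78 °C; used at once
Reagents that add atoms: trifluoromethanesulfonic anhydride O=S(=O)(OS(=O)(=O)C(F)(F)F)C(F)(F)F
Why: O-Sulfonylation of the primary alcohol with a hindered base should give the epoxy triflate without touching either stereocentre.

Step 5
Reactants: 7 (2R,2'R)-2,2'-bioxirane
Product: 8 (1R)-1-[(2R)-oxiran-2-yl]propan-1-ol
Conditions: MeMgBr (1.0 equiv), CuI (10 mol%), THF, −40 °C; aq. NH4Cl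
Reagents that add atoms: methylmagnesium bromide C[Mg]Br
Why: Copper-catalysed Grignard opening of one of the two homotopic terminal epoxides at its CH2 (SN2) should give a single epoxy alcohol, with C12 and C13 carried unchanged from the C2-symmetric bis-epoxide.

Step 6
Reactants: 8 (1R)-1-[(2R)-oxiran-2-yl]propan-1-ol
Product: 9 triethyl{(1R)-1-[(2R)-oxiran-2-yl]propoxy}silane
Conditions: TESCl, imidazole, CH2Cl2, 0 °C
Reagents that add atoms: chlorotriethylsilane CC[Si](Cl)(CC)CC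
Why: Silylation under weakly basic conditions protects the C13 hydroxyl without Payne rearrangement of the epoxy alcohol.

Step 7
Reactants: 10 acetylene; 6 [(2R,3S)-3-(prop-2-en-1-yl)oxiran-2-yl]methyl trifluoromethanesulfonate; 9 triethyl{(1R)-1-[(2R)-oxiran-2-yl]propoxy}silane
Product: 12 (3R,4R)-8-[(2R,3S)-3-(prop-2-en-1-yl)oxiran-2-yl]-3-[(triethylsilyl)oxy]oct-6-yn-4-ol, via terminal alkyne 11 (not isolated)
Conditions: HC≡CH (excess), n-BuLi (1.0 equiv), THF, −78 °C; 6, −78 to −30 °C; Ar purge; n-BuLi (1.0 equiv), −78 °C; 9, BF3·OEt2, −78 °C; aq. NH4Cl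
Reagents that add atoms: none
Why: Lithium acetylide displaces the primary triflate of 6 by SN2 (C8–C9) to give terminal alkyne 11; after the excess acetylene is purged, a second lithiation gives the alkynyllithium, which with BF3·OEt2 opens the terminal epoxide of 9 at its CH2 by SN2 (C10–C11). The closest known reactions are the alkylation of lithium acetylides with alkyl triflates and the BF3-mediated Yamaguchi-type alkynylation of epoxides, run here in sequence on acetylene as a two-carbon linchpin. No ring is closed and no stereocentre is created: C6 and C7 (cis-epoxide) and C12 and C13 come in from 6 and 9, and neither reacting carbon is stereogenic. The step needs chemoselectivity for the triflate over the internal epoxide, which the far better leaving group at −78 °C without Lewis acid should secure, and mono-alkylation of acetylene, which the acetylene excess (purged before the second lithiation) should secure. In the second stage the unhindered terminal epoxide of 9 must react before the 2,3-dialkyl epoxide of the nucleophile, which its lower substitution and the low temperature should ensure.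

Step 8
Reactants: 12 (3R,4R)-8-[(2R,3S)-3-(prop-2-en-1-yl)oxiran-2-yl]-3-[(triethylsilyl)oxy]oct-6-yn-4-ol
Product: 13 (3R,4R,6Z)-8-[(2R,3S)-3-(prop-2-en-1-yl)oxiran-2-yl]-3-[(triethylsilyl)oxy]oct-6-en-4-ol
Conditions: H2 (1 atm), Pd/CaCO3 poisoned with Pb(OAc)2, quinoline, EtOAc, rt
Reagents that add atoms: none
Why: Lindlar semihydrogenation converts the internal alkyne into the Z-alkene (C9=C10) by syn delivery of H2, and should leave the terminal alkene, the epoxide and the silyl ether untouched.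

Step 9
Reactants: 13 (3R,4R,6Z)-8-[(2R,3S)-3-(prop-2-en-1-yl)oxiran-2-yl]-3-[(triethylsilyl)oxy]oct-6-en-4-ol
Product: 14 {[(3R,4S,6Z)-4-bromo-8-[(2R,3S)-3-(prop-2-en-1-yl)oxiran-2-yl]oct-6-en-3-yl]oxy}triethylsilane
Conditions: CBr4, P(n-Oct)3, toluene, 50 °C
Reagents that add atoms: carbon tetrabromide BrC(Br)(Br)Br
Why: Appel bromination proceeds through the alkoxyphosphonium salt and SN2 attack of bromide, so the 12R alcohol should give the 12S bromide with inversion.

Step 10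
Reactants: 14 {[(3R,4S,6Z)-4-bromo-8-[(2R,3S)-3-(prop-2-en-1-yl)oxiran-2-yl]oct-6-en-3-yl]oxy}triethylsilane
Product: 15 (3R,4S,6Z)-4-bromo-8-[(2R,3S)-3-(prop-2-en-1-yl)oxiran-2-yl]oct-6-en-3-ol
Conditions: HF·pyridine, pyridine, THF, 0 °C
Reagents that add atoms: none
Why: Buffered fluoride cleaves the triethylsilyl ether without base, so the anti bromohydrin should not close to an epoxide and the cis-epoxide should survive.

Step 11
Reactants: 15 (3R,4S,6Z)-4-bromo-8-[(2R,3S)-3-(prop-2-en-1-yl)oxiran-2-yl]oct-6-en-3-ol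
Product: 16 (1S)-1-[(2S,4Z,7S,8R)-7-bromo-8-ethyl-3,6,7,8-tetrahydro-2H-oxocin-2-yl]but-3-en-1-ol
Conditions: Eu(fod)3, toluene, 100 °C
Reagents that add atoms: none
Why: Lewis-acid-promoted hydroxy-epoxide cyclisation in the 8-exo mode, helped by the Z-alkene in the tether, lets the C13 hydroxyl open the epoxide at C7 with SN2 inversion (7R epoxide to 7S ether), which frees the C6 hydroxyl and gives the 2,8-trans oxocene.

Step 12
Reactants: 16 (1S)-1-[(2S,4Z,7S,8R)-7-bromo-8-ethyl-3,6,7,8-tetrahydro-2H-oxocin-2-yl]but-3-en-1-ol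
Product: 17 (1S,3R,4S,6S,7S,9S)-4,6-dibromo-3-ethyl-9-(prop-2-en-1-yl)-2,8-dioxabicyclo[5.2.1]decane
Conditions: NBS, CH2Cl2, −20 to 0 °C, dark
Reagents that add atoms: N-bromosuccinimide O=C1CCC(=O)N1Br
Why: Transannular bromoetherification opens the bromonium ion of the ring Z-alkene at C9 with the C6 hydroxyl in the 5-exo mode; the C7 tether fixes the face of attack (9S) and anti addition across the Z-alkene fixes 10S, while the less electron-rich terminal alkene has no hydroxyl in reach.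

Step 13
Reactants: 17 (1S,3R,4S,6S,7S,9S)-4,6-dibromo-3-ethyl-9-(prop-2-en-1-yl)-2,8-dioxabicyclo[5.2.1]decane
Product: 19 2-[(1S,3R,4S,6S,7S,9S)-4,6-dibromo-3-ethyl-2,8-dioxabicyclo[5.2.1]decan-9-yl]acetaldehyde, via ozonide 18 (not isolated)
Conditions: O3, CH2Cl2, −78 °C; PPh3, −78 °C to rt
Reagents that add atoms: ozone [O-][O+]=O
Why: Ozonolysis with reductive work-up cleaves the only remaining alkene to the C4 aldehyde; ethers and secondary bromides are inert.

Step 14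
Reactants: 19 2-[(1S,3R,4S,6S,7S,9S)-4,6-dibromo-3-ethyl-2,8-dioxabicyclo[5.2.1]decan-9-yl]acetaldehyde; 20 1,3-bis[tri(propan-2-yl)silyl]prop-1-yne
Product: 22 {(3Z)-5-[(1S,3R,4S,6S,7S,9S)-4,6-dibromo-3-ethyl-2,8-dioxabicyclo[5.2.1]decan-9-yl]pent-3-en-1-yn-1-yl}tri(propan-2-yl)silane, via silyl alkoxide adduct 21 (not isolated)
Conditions: 20, n-BuLi, THF, −78 °C; then 19, −78 to 0 °C; aq. NH4Cl
Reagents that add atoms: none
Why: Peterson olefination with the lithiated bis-silyl propyne: the bulky silyl groups should favour the adduct whose syn elimination of silanolate gives the Z-enyne (C3=C4).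

Step 15
Reactants: 22 {(3Z)-5-[(1S,3R,4S,6S,7S,9S)-4,6-dibromo-3-ethyl-2,8-dioxabicyclo[5.2.1]decan-9-yl]pent-3-en-1-yn-1-yl}tri(propan-2-yl)silane
Product: 23 (1S,3R,4S,6S,7S,9S)-4,6-dibromo-3-ethyl-9-[(2Z)-pent-2-en-4-yn-1-yl]-2,8-dioxabicyclo[5.2.1]decane
Conditions: TBAF, THF, 0 °C, short reaction time
Reagents that add atoms: none
Why: Fluoride-induced protodesilylation of the alkynylsilane should free the terminal alkyne at 0 °C without displacing or eliminating the secondary bromides.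

Compound list
1 | prop-2-yn-1-ol | OCC#C | starting material
2 | 3-bromoprop-1-ene (allyl bromide) | C=CCBr | starting material
3 | hex-5-en-2-yn-1-ol | OCC#CCC=C | intermediate
4 | (2Z)-hexa-2,5-dien-1-ol | OC/C=C\CC=C | intermediate
5 | [(2R,3S)-3-(prop-2-en-1-yl)oxiran-2-yl]methanol | C=CC[C@@H]1O[C@@H]1CO | intermediate
6 | [(2R,3S)-3-(prop-2-en-1-yl)oxiran-2-yl]methyl trifluoromethanesulfonate | C=CC[C@@H]1O[C@@H]1COS(=O)(=O)C(F)(F)F | intermediate
7 | (2R,2'R)-2,2'-bioxirane | C1O[C@H]1[C@H]1CO1 | starting material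
8 | (1R)-1-[(2R)-oxiran-2-yl]propan-1-ol | CC[C@@H](O)[C@H]1CO1 | intermediate
9 | triethyl{(1R)-1-[(2R)-oxiran-2-yl]propoxy}silane | CC[C@@H](O[Si](CC)(CC)CC)[C@H]1CO1 | intermediate
10 | acetylene (ethyne) | C#C | starting material
11 | (2S,3R)-2-(prop-2-en-1-yl)-3-(prop-2-yn-1-yl)oxirane | C=CC[C@@H]1O[C@@H]1CC#C | intermediate
12 | (3R,4R)-8-[(2R,3S)-3-(prop-2-en-1-yl)oxiran-2-yl]-3-[(triethylsilyl)oxy]oct-6-yn-4-ol | C=CC[C@@H]1O[C@@H]1CC#CC[C@@H](O)[C@@H](CC)O[Si](CC)(CC)CC | intermediate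
13 | (3R,4R,6Z)-8-[(2R,3S)-3-(prop-2-en-1-yl)oxiran-2-yl]-3-[(triethylsilyl)oxy]oct-6-en-4-ol | C=CC[C@@H]1O[C@@H]1C/C=C\C[C@@H](O)[C@@H](CC)O[Si](CC)(CC)CC | intermediate
14 | {[(3R,4S,6Z)-4-bromo-8-[(2R,3S)-3-(prop-2-en-1-yl)oxiran-2-yl]oct-6-en-3-yl]oxy}triethylsilane | C=CC[C@@H]1O[C@@H]1C/C=C\C[C@H](Br)[C@@H](CC)O[Si](CC)(CC)CC | intermediate
15 | (3R,4S,6Z)-4-bromo-8-[(2R,3S)-3-(prop-2-en-1-yl)oxiran-2-yl]oct-6-en-3-ol | C=CC[C@@H]1O[C@@H]1C/C=C\C[C@H](Br)[C@@H](CC)O | intermediate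
16 | (1S)-1-[(2S,4Z,7S,8R)-7-bromo-8-ethyl-3,6,7,8-tetrahydro-2H-oxocin-2-yl]but-3-en-1-ol | C=CC[C@H](O)[C@@H]1C/C=C\C[C@H](Br)[C@@H](CC)O1 | intermediate
17 | (1S,3R,4S,6S,7S,9S)-4,6-dibromo-3-ethyl-9-(prop-2-en-1-yl)-2,8-dioxabicyclo[5.2.1]decane | C=CC[C@@H]1O[C@H]2C[C@@H]1O[C@H](CC)[C@@H](Br)C[C@@H]2Br | intermediate
18 | 3-{[(1S,3R,4S,6S,7S,9S)-4,6-dibromo-3-ethyl-2,8-dioxabicyclo[5.2.1]decan-9-yl]methyl}-1,2,4-trioxolane (ozonide, trioxolane carbon not assigned) | C1OC(C[C@@H]2O[C@H]3C[C@@H]2O[C@H](CC)[C@@H](Br)C[C@@H]3Br)OO1 | intermediate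
19 | 2-[(1S,3R,4S,6S,7S,9S)-4,6-dibromo-3-ethyl-2,8-dioxabicyclo[5.2.1]decan-9-yl]acetaldehyde | O=CC[C@@H]1O[C@H]2C[C@@H]1O[C@H](CC)[C@@H](Br)C[C@@H]2Br | intermediate
20 | 1,3-bis[tri(propan-2-yl)silyl]prop-1-yne | CC(C)[Si](C(C)C)(C(C)C)CC#C[Si](C(C)C)(C(C)C)C(C)C | starting material
21 | 1-[(1S,3R,4S,6S,7S,9S)-4,6-dibromo-3-ethyl-2,8-dioxabicyclo[5.2.1]decan-9-yl]-3,5-bis[tri(propan-2-yl)silyl]pent-4-yn-2-ol (lithium alkoxide in the flask; the two new centres not assigned) | CC(C)[Si](C(C)C)(C(C)C)C#CC([Si](C(C)C)(C(C)C)C(C)C)C(O)C[C@@H]1O[C@H]2C[C@@H]1O[C@H](CC)[C@@H](Br)C[C@@H]2Br | intermediate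
22 | {(3Z)-5-[(1S,3R,4S,6S,7S,9S)-4,6-dibromo-3-ethyl-2,8-dioxabicyclo[5.2.1]decan-9-yl]pent-3-en-1-yn-1-yl}tri(propan-2-yl)silane | CC(C)[Si](C(C)C)(C(C)C)C#C/C=C\C[C@@H]1O[C@H]2C[C@@H]1O[C@H](CC)[C@@H](Br)C[C@@H]2Br | intermediate
23 | (1S,3R,4S,6S,7S,9S)-4,6-dibromo-3-ethyl-9-[(2Z)-pent-2-en-4-yn-1-yl]-2,8-dioxabicyclo[5.2.1]decane | C#C/C=C\C[C@@H]1O[C@H]2C[C@@H]1O[C@H](CC)[C@@H](Br)C[C@@H]2Br | target

Total step count: 15. Longest linear sequence: 13 steps (steps 1–4 and 7–15).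

Steps most likely to fail

Step 11. The β-bromo alcohol of 15 is a weak nucleophile, so the 8-exo closure may be outrun by intermolecular epoxide opening or by 9-endo attack at C6. The fallback postpones the bromination so that an ordinary secondary alcohol closes the ring; it sets out from 13 and comes back at 16. Silylation of the C12 hydroxyl of 13 (TBSOTf, 2,6-lutidine, CH2Cl2, −78 °C) should give the bis-silyl ether tert-butyl{[(3R,4R,6Z)-8-[(2R,3S)-3-(prop-2-en-1-yl)oxiran-2-yl]-3-[(triethylsilyl)oxy]oct-6-en-4-yl]oxy}dimethylsilane F1. Selective cleavage of the triethylsilyl ether (PPTS, MeOH, 0 °C) should give the C13 alcohol (3R,4R,6Z)-4-{[tert-butyl(dimethyl)silyl]oxy}-8-[(2R,3S)-3-(prop-2-en-1-yl)oxiran-2-yl]oct-6-en-3-ol F2. The same cyclisation (Eu(fod)3, toluene, 100 °C) should give the oxocene (1S)-1-[(2S,4Z,7R,8R)-7-{[tert-butyl(dimethyl)silyl]oxy}-8-ethyl-3,6,7,8-tetrahydro-2H-oxocin-2-yl]but-3-en-1-ol F3. Acetylation (Ac2O, pyridine, DMAP) should give (1S)-1-[(2S,4Z,7R,8R)-7-{[tert-butyl(dimethyl)silyl]oxy}-8-ethyl-3,6,7,8-tetrahydro-2H-oxocin-2-yl]but-3-en-1-yl acetate F4. Desilylation (HF·pyridine, THF) should give (1S)-1-[(2S,4Z,7R,8R)-8-ethyl-7-hydroxy-3,6,7,8-tetrahydro-2H-oxocin-2-yl]but-3-en-1-yl acetate F5. Appel bromination with inversion on the ring (CBr4, P(n-Oct)3, toluene, 70 °C) should give (1S)-1-[(2S,4Z,7S,8R)-7-bromo-8-ethyl-3,6,7,8-tetrahydro-2H-oxocin-2-yl]but-3-en-1-yl acetate F6. Methanolysis (K2CO3, MeOH, 0 °C) then returns 16. This also replaces the acyclic Appel reaction of step 9.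

Step 7. In the one-pot sequence, residual lithium acetylide may be alkylated twice or may consume 9, and the BF3-activated internal epoxide of the alkynyllithium may be opened. The fallback uses a silyl-capped acetylene in separate operations; it sets out from 6 and comes back at 12. Lithium (trimethylsilyl)acetylide (ethynyltrimethylsilane, n-BuLi, THF, −78 °C) should displace the triflate of 6 to give trimethyl{3-[(2R,3S)-3-(prop-2-en-1-yl)oxiran-2-yl]prop-1-yn-1-yl}silane F7. Desilylation (K2CO3, MeOH) gives 11 as an isolated, purified compound. Lithiation (n-BuLi, THF, −78 °C) and addition of 9 with BF3·OEt2 then give 12.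

Step 12. Chemoselectivity may be lost through bromonium formation at the terminal alkene alongside the ring alkene. The fallback installs the silyl enyne first, so that the ring alkene is the only electron-rich alkene; it sets out from 16 and comes back at 22, replacing steps 12–14. Z-selective enyne cross-metathesis of 16 with (but-3-en-1-yn-1-yl)tri(propan-2-yl)silane (second-generation Grubbs catalyst (H2IMes)(PCy3)Cl2Ru=CHPh, CH2Cl2, 40 °C) should give (1S,3Z)-1-[(2S,4Z,7S,8R)-7-bromo-8-ethyl-3,6,7,8-tetrahydro-2H-oxocin-2-yl]-6-[tri(propan-2-yl)silyl]hex-3-en-5-yn-1-ol F8. Bromoetherification (NBS, CH2Cl2, −20 °C) then gives 22.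

Further compounds
F1 | step 11 | tert-butyl{[(3R,4R,6Z)-8-[(2R,3S)-3-(prop-2-en-1-yl)oxiran-2-yl]-3-[(triethylsilyl)oxy]oct-6-en-4-yl]oxy}dimethylsilane | C=CC[C@@H]1O[C@@H]1C/C=C\C[C@@H](O[Si](C)(C)C(C)(C)C)[C@@H](CC)O[Si](CC)(CC)CC
F2 | step 11 | (3R,4R,6Z)-4-{[tert-butyl(dimethyl)silyl]oxy}-8-[(2R,3S)-3-(prop-2-en-1-yl)oxiran-2-yl]oct-6-en-3-ol | C=CC[C@@H]1O[C@@H]1C/C=C\C[C@@H](O[Si](C)(C)C(C)(C)C)[C@@H](CC)O
F3 | step 11 | (1S)-1-[(2S,4Z,7R,8R)-7-{[tert-butyl(dimethyl)silyl]oxy}-8-ethyl-3,6,7,8-tetrahydro-2H-oxocin-2-yl]but-3-en-1-ol | C=CC[C@H](O)[C@@H]1C/C=C\C[C@@H](O[Si](C)(C)C(C)(C)C)[C@@H](CC)O1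
F4 | step 11 | (1S)-1-[(2S,4Z,7R,8R)-7-{[tert-butyl(dimethyl)silyl]oxy}-8-ethyl-3,6,7,8-tetrahydro-2H-oxocin-2-yl]but-3-en-1-yl acetate | C=CC[C@H](OC(C)=O)[C@@H]1C/C=C\C[C@@H](O[Si](C)(C)C(C)(C)C)[C@@H](CC)O1
F5 | step 11 | (1S)-1-[(2S,4Z,7R,8R)-8-ethyl-7-hydroxy-3,6,7,8-tetrahydro-2H-oxocin-2-yl]but-3-en-1-yl acetate | C=CC[C@H](OC(C)=O)[C@@H]1C/C=C\C[C@@H](O)[C@@H](CC)O1
F6 | step 11 | (1S)-1-[(2S,4Z,7S,8R)-7-bromo-8-ethyl-3,6,7,8-tetrahydro-2H-oxocin-2-yl]but-3-en-1-yl acetate | C=CC[C@H](OC(C)=O)[C@@H]1C/C=C\C[C@H](Br)[C@@H](CC)O1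
F7 | step 7 | trimethyl{3-[(2R,3S)-3-(prop-2-en-1-yl)oxiran-2-yl]prop-1-yn-1-yl}silane | C=CC[C@@H]1O[C@@H]1CC#C[Si](C)(C)C
F8 | step 12 | (1S,3Z)-1-[(2S,4Z,7S,8R)-7-bromo-8-ethyl-3,6,7,8-tetrahydro-2H-oxocin-2-yl]-6-[tri(propan-2-yl)silyl]hex-3-en-5-yn-1-ol | CC(C)[Si](C(C)C)(C(C)C)C#C/C=C\C[C@H](O)[C@@H]1C/C=C\C[C@H](Br)[C@@H](CC)O1
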